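## Retrosynthetic overview

1. Target 15 comes from 14 by enzymatic release of the primary 15-OH. 14 comes from 13 by acylation, and 13 from ketone 12, where hydride attack on the open α face gives the axial 6β-OH.
2. 12 comes from enone 9 by deconjugative α-oxygenation of the 7-en-6-one dienolate, which sets 7α-O and moves the alkene to C8=C9. 9 comes from 8 by allylic oxidation at C6.
3. 8 comes from the acyclic, pre-oxygenated "iso-geranylgeranyl" tetraene 6 in one head-to-tail cationic cascade. Ring A closes first (C4–C5), ring B second (C10–C9), and the C8 cation loses H-7, as on the way to the labdadienyl skeleton in nature. The C2 carbinol is the only control element.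
4. 6 comes from aldehyde 4 and methallylstannane 5 by catalytic asymmetric methallylation. 4 comes from farnesyl acetate 1 plus CO.

Assumption: labdane numbering is used for all bicyclic compounds, and 1 (pure 2E,6E isomer), 5 and Hg(OTf)2 are bought as such.

## Route

**Step 1**
Reactants: 1 (2E,6E)-farnesyl acetate
Product: 2 (2E,6E,10E)-12-hydroxy-3,7,11-trimethyldodeca-2,6,10-trien-1-yl acetate
Conditions: SeO2 (0.1 equiv), salicylic acid (0.1 equiv), t-BuOOH (3 equiv), CH2Cl2, 0 °C to rt; stop near 60% conversion and recycle 1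
Reagents that add atoms: tert-butyl hydroperoxide, CC(C)(C)OO
Why: Catalytic SeO2/t-BuOOH allylic hydroxylation (ene reaction, then [2,3]-sigmatropic shift) attacks the terminal, most electron-rich trisubstituted alkene and oxygenates its E-methyl group, the alkene next to the acetate being deactivated; no stereocentre is made and the E geometry follows from the [2,3] transition state.

**Step 2**
Reactants: 2 (2E,6E,10E)-12-hydroxy-3,7,11-trimethyldodeca-2,6,10-trien-1-yl acetate
Product: 3 (2E,6E,10E)-12-bromo-3,7,11-trimethyldodeca-2,6,10-trien-1-yl acetate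
Conditions: PBr3 (0.4 equiv), Et2O, 0 °C
Reagents that add atoms: phosphorus tribromide, BrP(Br)Br
Why: SN2 bromination of a primary allylic alcohol through its phosphite ester at 0 °C proceeds without allylic transposition or E/Z loss and leaves the acetate alone.

**Step 3**
Reactants: 3 (2E,6E,10E)-12-bromo-3,7,11-trimethyldodeca-2,6,10-trien-1-yl acetate
Product: 4 (2E,6E,10E)-3,7,11-trimethyl-13-oxotrideca-2,6,10-trien-1-yl acetate
Conditions: Pd(PPh3)4 (4 mol%), CO (3 atm), Bu3SnH (1.05 equiv, syringe pump, 3 h), THF, 50 °C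
Reagents that add atoms: carbon monoxide, [C-]#[O+]
Why: Palladium-catalysed carbonylative formylation of an allylic halide (Stille type): zerovalent palladium inserts into the C–Br bond much faster than into the hindered allylic acetate, CO inserts at the unsubstituted allyl terminus, and slow hydride transfer from tin releases the β,γ-unsaturated aldehyde under neutral conditions that do not conjugate it.

**Step 4**
Reactants: 4 (2E,6E,10E)-3,7,11-trimethyl-13-oxotrideca-2,6,10-trien-1-yl acetate; 5 tributyl(2-methylallyl)stannane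
Product: 6 (2E,6E,10E,13S)-13-hydroxy-3,7,11,15-tetramethylhexadeca-2,6,10,15-tetraen-1-yl acetate
Conditions: (S)-BINOL (20 mol%), Ti(OiPr)4 (10 mol%), 4 Å MS, CH2Cl2, −20 °C, 60 h; aq NaHCO3
Reagents that add atoms: none
Why: Keck asymmetric methallylation: the BINOL–titanium Lewis acid exposes the Si face of the aldehyde to the allylstannane (SE2′, open transition state), which sets the single carbinol centre as S (the future C2), typically in 90–95% ee, under conditions too mild to isomerise the skipped enal.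

**Step 5** (key step)
Reactants: 6 (2E,6E,10E,13S)-13-hydroxy-3,7,11,15-tetramethylhexadeca-2,6,10,15-tetraen-1-yl acetate
Product: 8 2α-hydroxylabda-7,13E-dien-15-yl acetate, via alkylmercury triflate 7 (not isolated)
Conditions: Hg(OTf)2 (1.2 equiv), PhNMe2 (1.2 equiv), MeNO2, −20 °C, 2 h; then NaBH4 (2 equiv), THF–H2O, 0 °C, 15 min
Reagents that add atoms: none
Why: Mercury-triflate-induced biomimetic polyene cyclization followed by reductive demercuration: divalent mercury stands in for the enzyme's proton and picks the 1,1-disubstituted alkene (the textbook order of oxymercuration rates), so the metal ends up on a carbon that becomes a C4 methyl group; the tertiary C4 cation is taken on by the two E-alkenes through a chair–chair array (anti additions give 5α-H, 10β-CH3 and the 9β side chain) in which the free carbinol, unable to trap any cation, stays equatorial to avoid the two syn-axial methyl groups and so fixes the absolute sense; and the amine-buffered medium removes the axial H-7 from the C8 cation before the acetate-deactivated 13,14-alkene can add.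

**Step 6**
Reactants: 8 2α-hydroxylabda-7,13E-dien-15-yl acetate
Product: 9 2α-hydroxy-6-oxolabda-7,13E-dien-15-yl acetate
Conditions: Cr(CO)6 (0.3 equiv), t-BuOOH (4 equiv, decane), MeCN, 80 °C
Reagents that add atoms: tert-butyl hydroperoxide, CC(C)(C)OO
Why: Chromium-carbonyl-catalysed t-BuOOH allylic oxidation, a method known to spare secondary alcohols, converts the only ring methylene next to the electron-rich 7,8-alkene into the 7-en-6-one, while the allylic positions of the side chain are deactivated by the acetate; no stereocentre is touched.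

**Step 7**
Reactants: 9 2α-hydroxy-6-oxolabda-7,13E-dien-15-yl acetate
Product: 12 2α,7α,15-triacetoxylabda-8,13E-dien-6-one, via dipotassium dienolate 10 (not isolated), via dipotassium dialkoxide 11 (not isolated)
Conditions: KN(SiMe3)2 (1.95 equiv), THF, −78 to −20 °C; 2-(phenylsulfonyl)-3-phenyloxaziridine (1.2 equiv), −78 °C; Ac2O (6 equiv), DMAP, −78 to 0 °C
Reagents that add atoms: 2-(phenylsulfonyl)-3-phenyloxaziridine, O=S(=O)(N1OC1c1ccccc1)c1ccccc1; acetic anhydride, CC(=O)OC(C)=O
Why: Deconjugative α-hydroxylation of an extended enolate with a Davis oxaziridine, then exhaustive acetylation: under equilibrating conditions the axial, π-aligned H-9 is lost to give the more substituted endocyclic dienolate (the α- to β-isophorone pattern); the electrophilic oxygen is taken up at the α-carbon C7 from the α face because the β face is screened by the axial methyl groups on C10 and C4, which sets 7α-O and leaves the alkene at C8=C9; and the Ac2O quench caps O-2 and O-7 and repairs any acetyl scrambling.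

**Step 8**
Reactants: 12 2α,7α,15-triacetoxylabda-8,13E-dien-6-one
Product: 13 2α,7α,15-triacetoxylabda-8,13E-dien-6β-ol
Conditions: NaBH4, THF–MeOH 4:1, −40 °C
Reagents that add atoms: none
Why: Substrate-controlled borohydride reduction: approach from the β face is blocked by the two syn-axial methyl groups, so hydride arrives from the α face and gives the axial 6β-alcohol, trans-diaxial to the 7α-acetate so that no acyl migration can follow; the esters are inert at −40 °C.

**Step 9**
Reactants: 13 2α,7α,15-triacetoxylabda-8,13E-dien-6β-ol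
Product: 14 2α,7α,15-triacetoxy-6β-isovaleroxylabda-8,13E-diene
Conditions: (i-BuCO)2O (4 equiv), DMAP (1 equiv), Et3N, toluene, 60 °C
Reagents that add atoms: isovaleric anhydride, CC(C)CC(=O)OC(=O)CC(C)C
Why: DMAP-catalysed (Steglich-type) acylation with the anhydride at 60 °C forces the only free, hindered axial hydroxyl into the isovalerate with retention, no other nucleophilic site being left.

**Step 10**
Reactants: 14 2α,7α,15-triacetoxy-6β-isovaleroxylabda-8,13E-diene
Product: 15 2α,7α-diacetoxy-6β-isovaleroxylabda-8,13E-dien-15-ol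
Conditions: immobilised Candida antarctica lipase B, n-BuOH (5 equiv), MTBE, 30 °C
Reagents that add atoms: none
Why: Lipase-catalysed regioselective transesterification: the enzyme accepts the unhindered primary terpenyl acetate but not the three secondary esters on the decalin, so only O-15 is set free and no stereocentre is affected.

## Compound list

1 | (2E,6E)-farnesyl acetate | CC(C)=CCC/C(C)=C/CC/C(C)=C/COC(C)=O | starting material
2 | (2E,6E,10E)-12-hydroxy-3,7,11-trimethyldodeca-2,6,10-trien-1-yl acetate | OC/C(C)=C/CC/C(C)=C/CC/C(C)=C/COC(C)=O | intermediate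
3 | (2E,6E,10E)-12-bromo-3,7,11-trimethyldodeca-2,6,10-trien-1-yl acetate | BrC/C(C)=C/CC/C(C)=C/CC/C(C)=C/COC(C)=O | intermediate
4 | (2E,6E,10E)-3,7,11-trimethyl-13-oxotrideca-2,6,10-trien-1-yl acetate | O=CC/C(C)=C/CC/C(C)=C/CC/C(C)=C/COC(C)=O | intermediate
5 | tributyl(2-methylallyl)stannane | C=C(C)C[Sn](CCCC)(CCCC)CCCC | starting material
6 | (2E,6E,10E,13S)-13-hydroxy-3,7,11,15-tetramethylhexadeca-2,6,10,15-tetraen-1-yl acetate | C=C(C)C[C@H](O)C/C(C)=C/CC/C(C)=C/CC/C(C)=C/COC(C)=O | intermediate
7 | 2α-hydroxy-18-(triflyloxymercurio)labda-7,13E-dien-15-yl acetate | O[C@H]1C[C@@](C)(C[Hg]OS(=O)(=O)C(F)(F)F)[C@@H]2CC=C(C)[C@H](CC/C(C)=C/COC(C)=O)[C@@]2(C)C1 | intermediate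
8 | 2α-hydroxylabda-7,13E-dien-15-yl acetate | O[C@H]1CC(C)(C)[C@@H]2CC=C(C)[C@H](CC/C(C)=C/COC(C)=O)[C@@]2(C)C1 | intermediate
9 | 2α-hydroxy-6-oxolabda-7,13E-dien-15-yl acetate | O[C@H]1CC(C)(C)[C@@H]2C(=O)C=C(C)[C@H](CC/C(C)=C/COC(C)=O)[C@@]2(C)C1 | intermediate
10 | dipotassium 2-alkoxide 6,8-dien-6-olate of 9 | [K+].[K+].[O-][C@H]1CC(C)(C)[C@@H]2C([O-])=CC(C)=C(CC/C(C)=C/COC(C)=O)[C@@]2(C)C1 | intermediate
11 | dipotassium 2α,7α-dialkoxide of 15-acetoxy-6-oxolabda-8,13E-diene | [K+].[K+].[O-][C@H]1CC(C)(C)[C@@H]2C(=O)[C@@H]([O-])C(C)=C(CC/C(C)=C/COC(C)=O)[C@@]2(C)C1 | intermediate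
12 | 2α,7α,15-triacetoxylabda-8,13E-dien-6-one | CC(=O)O[C@H]1CC(C)(C)[C@@H]2C(=O)[C@@H](OC(C)=O)C(C)=C(CC/C(C)=C/COC(C)=O)[C@@]2(C)C1 | intermediate
13 | 2α,7α,15-triacetoxylabda-8,13E-dien-6β-ol | CC(=O)O[C@H]1CC(C)(C)[C@@H]2[C@H](O)[C@@H](OC(C)=O)C(C)=C(CC/C(C)=C/COC(C)=O)[C@@]2(C)C1 | intermediate
14 | 2α,7α,15-triacetoxy-6β-isovaleroxylabda-8,13E-diene | CC(=O)O[C@H]1CC(C)(C)[C@@H]2[C@H](OC(=O)CC(C)C)[C@@H](OC(C)=O)C(C)=C(CC/C(C)=C/COC(C)=O)[C@@]2(C)C1 | intermediate
15 | 2α,7α-diacetoxy-6β-isovaleroxylabda-8,13E-dien-15-ol | CC(=O)O[C@H]1CC(C)(C)[C@@H]2[C@H](OC(=O)CC(C)C)[C@@H](OC(C)=O)C(C)=C(CC/C(C)=C/CO)[C@@]2(C)C1 | target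

## Step count and risks

Total step count: 10. Longest linear sequence: 10 (1 to 15).

**Step 5 (cascade).** The C8 cation may be captured by the 13,14-alkene to give a tricycle, or proton loss may be unselective. The fallback sets out from 6 and comes back at 8. It switches the side-chain alkene off electronically instead of relying on the buffer.
- K2CO3 in MeOH turns 6 into (2E,6E,10E,13S)-3,7,11,15-tetramethylhexadeca-2,6,10,15-tetraene-1,13-diol F1.
- MnO2 oxidises only the allylic alcohol of F1 to (2E,6E,10E,13S)-13-hydroxy-3,7,11,15-tetramethylhexadeca-2,6,10,15-tetraenal F2, whose conjugated alkene is no longer a π-nucleophile.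
- Hg(OTf)2 with PhNMe2 then gives 2α-hydroxy-18-(triflyloxymercurio)labda-7,13E-dien-15-al F3.
- NaBH4 removes the metal and reduces the aldehyde in the same flask to labda-7,13E-diene-2α,15-diol F4.
- Lipase with vinyl acetate acetylates only the primary hydroxyl to give 8.

**Step 6 (allylic oxidation).** Attack at the tertiary H-9, which would give the 8-en-7-one, or attack on the side chain may compete. The fallback sets out from 8 and comes back at 12. It replaces C–H oxidation by alkene functionalisation and oxidative transposition.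
- Ac2O in pyridine gives 2α,15-diacetoxylabda-7,13E-diene F5.
- PhSeCl in MeCN–H2O adds trans-diaxially across the only electron-rich alkene to give 2α,15-diacetoxy-7α-(phenylselanyl)labd-13E-en-8β-ol F6.
- H2O2 forms the selenoxide 2α,15-diacetoxy-7α-(phenylseleninyl)labd-13E-en-8β-ol F7. This can eliminate only towards C6 and gives 2α,15-diacetoxylabda-6,13E-dien-8β-ol F8.
- Pyridinium chlorochromate, C5H5NH[CrO3Cl], carries out the oxidative 1,3-transposition of this tertiary allylic alcohol to 2α,15-diacetoxylabda-7,13E-dien-6-one F9.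
- F9 gives 12 under the conditions of step 7 with one equivalent less of base.

**Step 7 (extended enolate).** Exocyclic deprotonation at C17, oxygenation at the γ-carbon, or base damage to the esters may intervene. The fallback sets out from 9 and comes back at 12. It uses a neutral enol ether and an oxidant that cannot touch tetrasubstituted alkenes.
- Me3SiOTf with Et3N (rt, thermodynamic control) gives 15-acetoxy-2α,6-bis(trimethylsilyloxy)labda-6,8,13E-triene F10.
- OsO4 (2 mol%) with N-methylmorpholine N-oxide dihydroxylates only the electron-rich C6=C7 enol ether bond, from the α face. A citric acid wash then gives 15-acetoxy-2α,7α-dihydroxylabda-8,13E-dien-6-one F11.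
- Ac2O with DMAP converts F11 into 12.

## Further compounds

F1 | step 5 | (2E,6E,10E,13S)-3,7,11,15-tetramethylhexadeca-2,6,10,15-tetraene-1,13-diol | C=C(C)C[C@H](O)C/C(C)=C/CC/C(C)=C/CC/C(C)=C/CO
F2 | step 5 | (2E,6E,10E,13S)-13-hydroxy-3,7,11,15-tetramethylhexadeca-2,6,10,15-tetraenal | C=C(C)C[C@H](O)C/C(C)=C/CC/C(C)=C/CC/C(C)=C/C=O
F3 | step 5 | 2α-hydroxy-18-(triflyloxymercurio)labda-7,13E-dien-15-al | O[C@H]1C[C@@](C)(C[Hg]OS(=O)(=O)C(F)(F)F)[C@@H]2CC=C(C)[C@H](CC/C(C)=C/C=O)[C@@]2(C)C1
F4 | step 5 | labda-7,13E-diene-2α,15-diol | O[C@H]1CC(C)(C)[C@@H]2CC=C(C)[C@H](CC/C(C)=C/CO)[C@@]2(C)C1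
F5 | step 6 | 2α,15-diacetoxylabda-7,13E-diene | CC(=O)O[C@H]1CC(C)(C)[C@@H]2CC=C(C)[C@H](CC/C(C)=C/COC(C)=O)[C@@]2(C)C1
F6 | step 6 | 2α,15-diacetoxy-7α-(phenylselanyl)labd-13E-en-8β-ol | CC(=O)O[C@H]1CC(C)(C)[C@@H]2C[C@@H]([Se]c3ccccc3)[C@](C)(O)[C@H](CC/C(C)=C/COC(C)=O)[C@@]2(C)C1
F7 | step 6 | 2α,15-diacetoxy-7α-(phenylseleninyl)labd-13E-en-8β-ol | CC(=O)O[C@H]1CC(C)(C)[C@@H]2C[C@@H]([Se](=O)c3ccccc3)[C@](C)(O)[C@H](CC/C(C)=C/COC(C)=O)[C@@]2(C)C1
F8 | step 6 | 2α,15-diacetoxylabda-6,13E-dien-8β-ol | CC(=O)O[C@H]1CC(C)(C)[C@@H]2C=C[C@](C)(O)[C@H](CC/C(C)=C/COC(C)=O)[C@@]2(C)C1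
F9 | step 6 | 2α,15-diacetoxylabda-7,13E-dien-6-one | CC(=O)O[C@H]1CC(C)(C)[C@@H]2C(=O)C=C(C)[C@H](CC/C(C)=C/COC(C)=O)[C@@]2(C)C1
F10 | step 7 | 15-acetoxy-2α,6-bis(trimethylsilyloxy)labda-6,8,13E-triene | C[Si](C)(C)O[C@H]1CC(C)(C)[C@@H]2C(O[Si](C)(C)C)=CC(C)=C(CC/C(C)=C/COC(C)=O)[C@@]2(C)C1
F11 | step 7 | 15-acetoxy-2α,7α-dihydroxylabda-8,13E-dien-6-one | O[C@H]1CC(C)(C)[C@@H]2C(=O)[C@@H](O)C(C)=C(CC/C(C)=C/COC(C)=O)[C@@]2(C)C1
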